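**Retrosynthetic overview**
1. Target 13 ⇒ tetramethyl ether 12. A self-limiting thiolate O-demethylation removes three of the four OMe groups.
2. 12 ⇒ dibromide 7 + 2 × p-anisaldehyde 8. Both central-ring–CH2Ar bonds are cut at once: the aldehyde carbon acts as a nucleophile (N–H hydrazone, a d1 umpolung synthon) towards the electrophilic C–Br carbons under nickel catalysis.
3. 7 ⇒ 3,5-dimethoxybibenzyl 5 by a symmetry-controlled double bromination.
4. 5 ⇒ styrene 1 + 1-bromo-3,5-dimethoxybenzene 3 by hydroboration and B-alkyl Suzuki–Miyaura coupling.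
5. No ring is formed, since all four benzene rings are bought. The phenethyl ring is attached first, then both anisyl rings together.

Assumption: the target has no stereocentre, stereogenic axis or double bond and is achiral, so there is no enantiomer to select. The only stereodescriptor in the route is the E geometry of the transient hydrazone.

**Step 1**
Reactants: 1 styrene; 2 9-BBN-H (9-borabicyclo[3.3.1]nonane); 3 1-bromo-3,5-dimethoxybenzene
Product: 5 3,5-dimethoxybibenzyl, via phenethylborane 4 (not isolated)
Conditions: 1 (1.2 equiv), 2 (0.5 M in THF, 1.3 equiv), 0 °C to rt, 4 h; then 3, PdCl2(dppf) (3 mol %), 3 M aq NaOH (3 equiv), THF, 65 °C, 12 h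
Reagents that add atoms: none
Why: 9-BBN-H adds to styrene with more than 98 % anti-Markovnikov selectivity, and the primary borane 4 transmetalates under hydroxide activation in a B-alkyl Suzuki–Miyaura coupling (dppf suppresses β-hydride elimination), giving the bibenzyl in one pot with no stereocentre formed.

**Step 2**
Reactants: 5 3,5-dimethoxybibenzyl
Product: 7 2,6-dibromo-3,5-dimethoxybibenzyl, via monobromide 6 (not isolated)
Conditions: NBS (2.05 equiv), MeCN, 0 °C to rt, dark, 3 h
Reagents that add atoms: N-bromosuccinimide (NBS), O=C1CCC(=O)N1Br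
Why: Electrophilic aromatic bromination is directed by both OMe groups to the two equivalent positions that are ortho to one OMe and para to the other (C2 and C6), while the crowded C4 between the OMe groups and the unactivated phenyl ring react much more slowly, as in the 2,6-dibromination of 3,5-dimethoxytoluene, and no stereocentre is formed.

**Step 3 (key step)**
Reactants: 7 2,6-dibromo-3,5-dimethoxybibenzyl; 8 4-methoxybenzaldehyde; 9 hydrazine monohydrate
Product: 12 1,5-dimethoxy-2,4-bis(4-methoxybenzyl)-3-(2-phenylethyl)benzene, via hydrazone 10 (not isolated), via monocoupled bromide 11 (not isolated)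
Conditions: 8 (4.0 equiv), 9 (4.4 equiv), THF, rt, 1 h, Na2SO4; then 7 (1.0 equiv), Ni(cod)2 (20 mol %), PMe3 (40 mol %), K3PO4 (5 equiv), THF/1,4-dioxane, 100 °C (sealed tube), 24 h
Reagents that add atoms: none
Why: Proposed new method: the N-unsubstituted hydrazone 10 is an aza-enamine whose former aldehyde carbon is nucleophilic (a traceless acyl-anion/benzyl-anion equivalent), so it can be joined to the likewise electrophilic C–Br carbons of 7; zerovalent nickel carrying the small, strongly donating PMe3 inserts into the hindered, electron-rich C–Br bond, the hydrazone (its N–H acidified by coordination and removed by K3PO4) binds to the divalent aryl-nickel centre through nitrogen and slips to its carbon terminus, C–C reductive elimination and Wolff–Kishner-type loss of N2 leave a CH2 link, and the cycle repeats at the second, mirror-related bromide of 11; the closest known reaction type is the nickel/PMe3-catalysed Wolff–Kishner-type cross-coupling of aryl aldehyde hydrazones with simple aryl bromides and iodides, extended here to a twofold coupling at di-ortho-substituted positions, and no stereocentre is formed.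

**Step 4**
Reactants: 12 1,5-dimethoxy-2,4-bis(4-methoxybenzyl)-3-(2-phenylethyl)benzene
Product: 13 2,4-bis(4-hydroxybenzyl)-5-methoxy-3-(2-phenylethyl)phenol (IN1158)
Conditions: NaSEt (10 equiv), DMF, 150 °C, Ar, 8 h; then 1 M HCl
Reagents that add atoms: none
Why: Thiolate SN2 O-demethylation cleaves one OMe on each of the three methoxy-bearing rings and then stops, because removing the last central OMe would put a second negative charge on an already anionic phenoxide ring (the behaviour that turns 3,5-dimethoxytoluene cleanly into orcinol monomethyl ether), and since the two central OMe groups are mirror-related only one product can form and no stereocentre is involved.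

**Compound list**
1 | styrene | C=Cc1ccccc1 | starting material
2 | 9-borabicyclo[3.3.1]nonane (9-BBN-H) | B1C2CCCC1CCC2 | starting material
3 | 1-bromo-3,5-dimethoxybenzene | COc1cc(Br)cc(OC)c1 | starting material
4 | 9-(2-phenylethyl)-9-borabicyclo[3.3.1]nonane (not isolated) | C(Cc1ccccc1)B1C2CCCC1CCC2 | intermediate
5 | 3,5-dimethoxybibenzyl = 1,3-dimethoxy-5-(2-phenylethyl)benzene | COc1cc(OC)cc(CCc2ccccc2)c1 | intermediate
6 | 2-bromo-1,5-dimethoxy-3-(2-phenylethyl)benzene (not isolated) | COc1cc(OC)c(Br)c(CCc2ccccc2)c1 | intermediate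
7 | 2,6-dibromo-3,5-dimethoxybibenzyl = 2,4-dibromo-1,5-dimethoxy-3-(2-phenylethyl)benzene | COc1cc(OC)c(Br)c(CCc2ccccc2)c1Br | intermediate
8 | 4-methoxybenzaldehyde (p-anisaldehyde) | COc1ccc(C=O)cc1 | starting material
9 | hydrazine monohydrate | NN.O | starting material
10 | (E)-4-methoxybenzaldehyde hydrazone (not isolated) | COc1ccc(/C=N/N)cc1 | intermediate
11 | 2-bromo-1,5-dimethoxy-4-(4-methoxybenzyl)-3-(2-phenylethyl)benzene (not isolated) | COc1ccc(Cc2c(OC)cc(OC)c(Br)c2CCc2ccccc2)cc1 | intermediate
12 | 1,5-dimethoxy-2,4-bis(4-methoxybenzyl)-3-(2-phenylethyl)benzene | COc1ccc(Cc2c(OC)cc(OC)c(Cc3ccc(OC)cc3)c2CCc2ccccc2)cc1 | intermediate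
13 | 2,4-bis(4-hydroxybenzyl)-5-methoxy-3-(2-phenylethyl)phenol (IN1158, achiral) | COc1cc(O)c(Cc2ccc(O)cc2)c(CCc2ccccc2)c1Cc1ccc(O)cc1 | target

**Total step count:** 4. **Longest linear sequence:** 4 (1/3 → 5 → 7 → 12 → 13).

**Steps most likely to fail**

1. **Step 3.** The di-ortho-substituted aryl group on divalent nickel may be too inert. It may also be diverted to hydrodebromination or to N-arylation of the hydrazone. The fallback sets out from 7 and comes back at 12. It keeps the reversed polarity but swaps the roles of the partners.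
   - Double Br/Li exchange of 7 (n-BuLi, THF, −78 °C), a DMF quench and aqueous HCl work-up give 4,6-dimethoxy-2-(2-phenylethyl)benzene-1,3-dicarbaldehyde F1.
   - Hydrazine monohydrate in THF turns F1 into its (E,E)-bis-hydrazone F2.
   - This twofold carbon nucleophile is coupled under Ni(cod)2/PMe3/K3PO4 with purchased, unhindered 4-bromoanisole (2.5 equiv) to give 12. Oxidative addition and the nickel-bound aryl group are then free of ortho substituents.

2. **Step 4.** The two 4-alkylanisole ethers may cleave incompletely, or the separation of partly demethylated material may be poor. The fallback sets out from 5 and comes back at 13. It differentiates the oxygens early and ends with a hydrogenolysis.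
   - NaSEt in DMF removes one methyl group of 5 to give 3-methoxy-5-(2-phenylethyl)phenol F3.
   - Benzyl bromide and K2CO3 in acetone give 1-(benzyloxy)-3-methoxy-5-(2-phenylethyl)benzene F4.
   - NBS (2 equiv) in MeCN gives 1-(benzyloxy)-2,4-dibromo-5-methoxy-3-(2-phenylethyl)benzene F5.
   - Purchased 4-(benzyloxy)benzaldehyde and hydrazine monohydrate give (E)-4-(benzyloxy)benzaldehyde hydrazone F6.
   - F6 is coupled twice with F5 under the conditions of step 3 to give 1-(benzyloxy)-2,4-bis[4-(benzyloxy)benzyl]-5-methoxy-3-(2-phenylethyl)benzene F7.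
   - H2 (1 atm) over Pd/C in EtOAc/EtOH removes all three benzyl groups and gives 13.

3. **Step 1.** Protodeboronation or β-hydride elimination of the alkylborane may lower the yield. The fallback sets out from 1 and 3 and comes back at 5.
   - A Heck reaction (Pd(OAc)2, P(o-tol)3, NaOAc, DMF, 110 °C) gives (E)-3,5-dimethoxystilbene F8.
   - F8 is hydrogenated (H2, Pd/C, EtOAc, rt) to 5.

**Further compounds**
F1 | step 3 | 4,6-dimethoxy-2-(2-phenylethyl)benzene-1,3-dicarbaldehyde | COc1cc(OC)c(C=O)c(CCc2ccccc2)c1C=O
F2 | step 3 | (E,E)-bis-hydrazone of 4,6-dimethoxy-2-(2-phenylethyl)benzene-1,3-dicarbaldehyde | COc1cc(OC)c(/C=N/N)c(CCc2ccccc2)c1/C=N/N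
F3 | step 4 | 3-methoxy-5-(2-phenylethyl)phenol | COc1cc(O)cc(CCc2ccccc2)c1
F4 | step 4 | 1-(benzyloxy)-3-methoxy-5-(2-phenylethyl)benzene | COc1cc(OCc2ccccc2)cc(CCc2ccccc2)c1
F5 | step 4 | 1-(benzyloxy)-2,4-dibromo-5-methoxy-3-(2-phenylethyl)benzene | COc1cc(OCc2ccccc2)c(Br)c(CCc2ccccc2)c1Br
F6 | step 4 | (E)-4-(benzyloxy)benzaldehyde hydrazone | N/N=C/c1ccc(OCc2ccccc2)cc1
F7 | step 4 | 1-(benzyloxy)-2,4-bis[4-(benzyloxy)benzyl]-5-methoxy-3-(2-phenylethyl)benzene | COc1cc(OCc2ccccc2)c(Cc2ccc(OCc3ccccc3)cc2)c(CCc2ccccc2)c1Cc1ccc(OCc2ccccc2)cc1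
F8 | step 1 | (E)-3,5-dimethoxystilbene | COc1cc(OC)cc(/C=C/c2ccccc2)c1
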